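**Assumption:** the target has no stereocentres (it is achiral), so no stereocontrol is needed; one-pot alkylation/saponification sequences are counted as one step.

## Retrosynthetic overview
1. Target 11 ⇒ 2'-O-methylgyrophoric acid 10: the ring-A C5–O bond is made last, by a radical Teuber oxidation (Fremy's salt) followed by reduction.
2. 10 ⇒ ring-A acid 8 + didepside 7; 7 ⇒ ring-B acid 5 + orsellinic acid 3 (aroyl chloride + phenoxide, acceptor carboxyl left free).
3. 3, 5 and 8 ⇒ methyl orsellinate 2 by differential O-alkylation and saponification.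
4. 2 ⇒ 2 × methyl acetoacetate 1.
5. Ring formation: the only ring-forming event is step 1 (one batch of orsellinate supplies rings A, B and C); B–C is joined first, then A, then A is oxygenated.

## Route

**Step 1**
Reactants: 1, methyl acetoacetate (2 molecules)
Product: 2, methyl 2,4-dihydroxy-6-methylbenzoate (methyl orsellinate)
Conditions: NaH (1.05 equiv), THF, 0 °C; n-BuLi (1.0 equiv), −78 °C → reflux; aq. HCl
Reagents that add atoms: none
Why: Self-Claisen condensation of the acetoacetate dianion at its γ-carbon gives methyl 3,5,7-trioxooctanoate, which closes by intramolecular aldol condensation and aromatises (biomimetic polyketide cyclisation); no stereocentre.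

**Step 2**
Reactants: 2, methyl orsellinate
Product: 3, 2,4-dihydroxy-6-methylbenzoic acid (orsellinic acid)
Conditions: KOH (5 equiv), DMSO–H2O, 80 °C, N2; then 1 M HCl, 0 °C
Reagents that add atoms: potassium hydroxide, [K+].[OH-]
Why: Saponification of a hindered benzoate in aqueous DMSO; cold acidification avoids decarboxylation of the β-resorcylic acid.

**Step 3**
Reactants: 2, methyl orsellinate
Product: 4, methyl 4-(benzyloxy)-2-hydroxy-6-methylbenzoate
Conditions: BnBr (1.05 equiv), K2CO3, acetone, reflux
Reagents that add atoms: benzyl bromide, BrCc1ccccc1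
Why: Williamson etherification; the 2-OH is hydrogen-bonded to the ester carbonyl, so only the more acidic 4-OH is alkylated.

**Step 4**
Reactants: 4, methyl 4-(benzyloxy)-2-hydroxy-6-methylbenzoate
Product: 5, 4-(benzyloxy)-2-methoxy-6-methylbenzoic acid
Conditions: MeI (1.5 equiv), KOH, DMSO, rt; then H2O, 100 °C; HCl
Reagents that add atoms: iodomethane, CI; potassium hydroxide, [K+].[OH-]
Why: One-pot Williamson O-methylation of the chelated 2-OH under KOH/DMSO, then saponification of the hindered ester; the benzyl ether is inert to both.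

**Step 5**
Reactants: 5, 4-(benzyloxy)-2-methoxy-6-methylbenzoic acid; 3, orsellinic acid
Product: 6, 4-{[4-(benzyloxy)-2-methoxy-6-methylbenzoyl]oxy}-2-hydroxy-6-methylbenzoic acid
Conditions: 5, (COCl)2, cat. DMF, CH2Cl2, 0 °C → rt, evaporate (acid chloride in situ); add to 3 (1.1 equiv) + NaH (2.2 equiv), THF–DMF, 0 °C; dil. HCl
Reagents that add atoms: none
Why: Fischer-type depside acylation (Schotten–Baumann): in the carboxylate/4-phenoxide dianion of 3 the phenoxide is much the better nucleophile and the 2-OH stays chelated, so the aroyl chloride gives the 4-O-aryl ester, and any mixed anhydride is hydrolysed on work-up.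

**Step 6**
Reactants: 6
Product: 7, 2-hydroxy-4-[(4-hydroxy-2-methoxy-6-methylbenzoyl)oxy]-6-methylbenzoic acid (2'-O-methyllecanoric acid)
Conditions: H2 (1 atm), 10% Pd/C, EtOAc–THF, rt
Reagents that add atoms: none
Why: Hydrogenolysis of the benzyl ether; aryl ester, acid and arenes are untouched.

**Step 7**
Reactants: 2, methyl orsellinate
Product: 8, 2,4-bis(benzyloxy)-6-methylbenzoic acid
Conditions: BnBr (2.5 equiv), KOH, DMSO, rt; then H2O, 110 °C; HCl
Reagents that add atoms: benzyl bromide, BrCc1ccccc1; potassium hydroxide, [K+].[OH-]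
Why: One-pot exhaustive Williamson benzylation (KOH/DMSO also alkylates the chelated 2-OH) and saponification; a fully protected acid avoids self-condensation of a free 2-hydroxyaroyl chloride in step 8.

**Step 8**
Reactants: 8, 2,4-bis(benzyloxy)-6-methylbenzoic acid; 7, 2'-O-methyllecanoric acid
Product: 9, 4-{[4-({2,4-bis(benzyloxy)-6-methylbenzoyl}oxy)-2-methoxy-6-methylbenzoyl]oxy}-2-hydroxy-6-methylbenzoic acid
Conditions: 8, (COCl)2, cat. DMF, CH2Cl2, 0 °C → rt, evaporate (acid chloride in situ); add to 7 + NaH (2.1 equiv), THF–DMF, 0 °C; dil. HCl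
Reagents that add atoms: none
Why: Second Fischer-type acylation: the dianion of 7 carries its only phenoxide at ring-B O-4' (the ring-C 2-OH stays chelated to the carboxylate), and the di-ortho-substituted B–C ester resists transesterification at 0 °C.

**Step 9**
Reactants: 9
Product: 10, 4-({4-[(2,4-dihydroxy-6-methylbenzoyl)oxy]-2-methoxy-6-methylbenzoyl}oxy)-2-hydroxy-6-methylbenzoic acid (2'-O-methylgyrophoric acid)
Conditions: H2 (1 atm), 10% Pd/C, EtOAc–THF, rt
Reagents that add atoms: none
Why: Global hydrogenolysis of both benzyl ethers; the depside esters are stable.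

**Step 10 (key step)**
Reactants: 10, 2'-O-methylgyrophoric acid
Product: 11, 2-hydroxy-4-({2-methoxy-6-methyl-4-[(2,4,5-trihydroxy-6-methylbenzoyl)oxy]benzoyl}oxy)-6-methylbenzoic acid (target)
Conditions: Fremy's salt (2.5 equiv), KH2PO4/Na2HPO4 buffer (pH ≈ 7), acetone–H2O, 0 °C → rt, Ar, dark; then aq. Na2S2O4, 0 °C; HCl to pH 2
Reagents that add atoms: potassium nitrosodisulfonate (Fremy's salt), [O]N(S(=O)(=O)[O-])S(=O)(=O)[O-].[K+].[K+]
Why: Proposed new method: late-stage, ring-selective Teuber oxidation of an unprotected tridepside — the nitrosodisulfonate radical abstracts H from the only resorcinol-type ring (A; ring B has no free OH and ring C has a single chelated OH on an acyloxy-deactivated salicylate), a second Fremy radical couples with the aryloxyl radical at C5 (para to the chelated 2-OH and ortho to 4-OH, the only site leading to a p-quinone) to form the C5–O bond, loss of imidodisulfonate gives the 2-hydroxy-1,4-benzoquinone (not isolated), and dithionite reduces it to the 2,4,5-triol; the closest known reactions are the Teuber oxidation of resorcinols to 2-hydroxy-1,4-benzoquinones and the C8 para-oxygenation of chelated 5,7-dihydroxyflavones.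

## Compound list
1 | methyl acetoacetate | CC(=O)CC(=O)OC | starting material
2 | methyl 2,4-dihydroxy-6-methylbenzoate (methyl orsellinate) | COC(=O)c1c(C)cc(O)cc1O | intermediate
3 | 2,4-dihydroxy-6-methylbenzoic acid (orsellinic acid) | OC(=O)c1c(C)cc(O)cc1O | intermediate
4 | methyl 4-(benzyloxy)-2-hydroxy-6-methylbenzoate | COC(=O)c1c(C)cc(OCc2ccccc2)cc1O | intermediate
5 | 4-(benzyloxy)-2-methoxy-6-methylbenzoic acid | COc1cc(OCc2ccccc2)cc(C)c1C(=O)O | intermediate
6 | 4-{[4-(benzyloxy)-2-methoxy-6-methylbenzoyl]oxy}-2-hydroxy-6-methylbenzoic acid | COc1cc(OCc2ccccc2)cc(C)c1C(=O)Oc1cc(C)c(C(=O)O)c(O)c1 | intermediate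
7 | 2-hydroxy-4-[(4-hydroxy-2-methoxy-6-methylbenzoyl)oxy]-6-methylbenzoic acid (2'-O-methyllecanoric acid) | COc1cc(O)cc(C)c1C(=O)Oc1cc(C)c(C(=O)O)c(O)c1 | intermediate
8 | 2,4-bis(benzyloxy)-6-methylbenzoic acid | Cc1cc(OCc2ccccc2)cc(OCc2ccccc2)c1C(=O)O | intermediate
9 | tridepside acid with ring A 2,4-di-O-benzyl | COc1cc(OC(=O)c2c(OCc3ccccc3)cc(OCc3ccccc3)cc2C)cc(C)c1C(=O)Oc1cc(C)c(C(=O)O)c(O)c1 | intermediate
10 | 2'-O-methylgyrophoric acid | COc1cc(OC(=O)c2c(O)cc(O)cc2C)cc(C)c1C(=O)Oc1cc(C)c(C(=O)O)c(O)c1 | intermediate
11 | 2-hydroxy-4-({2-methoxy-6-methyl-4-[(2,4,5-trihydroxy-6-methylbenzoyl)oxy]benzoyl}oxy)-6-methylbenzoic acid | COc1cc(OC(=O)c2c(O)cc(O)c(O)c2C)cc(C)c1C(=O)Oc1cc(C)c(C(=O)O)c(O)c1 | target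

## Summary
Total steps: 10.
Longest linear sequence: 8 (steps 1 → 3 → 4 → 5 → 6 → 8 → 9 → 10).

Steps most likely to fail, with fallbacks:
1. **Step 10 (late-stage Teuber oxidation).** Risks are slow oxidation of the ester-deactivated ring A, C3 versus C5 attack, competing oxidation of ring C, and lability of the quinone ester. Fallback: make the C5–O bond early by the same Teuber/dithionite sequence on methyl orsellinate 2, convert to 2,4,5-tris(benzyloxy)-6-methylbenzoic acid, use it in place of 8, and finish with the hydrogenolysis.
2. **Step 8 (acylation of the hydroxy-acid dianion of 7).** Risks are mixed-anhydride formation and phenoxide-induced depside scrambling. Fallback: first convert 7 to its benzyl ester (BnBr, KHCO3, DMF, carboxylate-selective), couple the neutral phenol with 8 using TFAA in toluene, and remove all three benzyl groups in the one hydrogenolysis (one extra step).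
3. **Step 5 (acylation of unprotected orsellinic acid).** Risks are the same as in step 8, plus ionisation or hydrolysis of the electron-rich aroyl chloride. Fallback: use benzyl orsellinate (from 3, BnBr, KHCO3) as acceptor in a TFAA-mediated condensation with acid 5; the step 6 hydrogenolysis then removes both benzyl groups and gives the same intermediate 7 (one extra step).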